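**Retrosynthetic overview** (benzofuran numbering: O1, C2 lactone C=O, C3, C3a, C4, C5, C6, C7, C7a)
1. Target ⇐ a fully substituted p-quinone carrying the C3 arylacetate side chain on C3a: O-dealkylation, prototropy to the C3=C3a quinone methide and O1–C2 lactonisation, with no redox step; the lactone ring is formed last.
2. Key disconnection: that quinone ⇐ a 4-allenyl-4-hydroxycyclobutenone. Thermal 4π opening of the C5–C7a bond and 6π closure C7a→C3a expand the squarate ring (C5, C6, C7, C7a with their three oxygens and the C7 phenyl) into the hexasubstituted ring C3a–C4–C5–C6–C7–C7a. The allene C4=C3a=C3 supplies both 4-oxyphenyl-bearing carbons and the C3=C3a unsaturation of the quinone methide.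
3. Allenyl cyclobutenone ⇐ 3-isopropoxy-4-phenylcyclobutenedione + a silyl alkynyl ketene acetal (C4–C5 bond, γ-selective alkynylogous Mukaiyama aldol).
4. Cyclobutenedione ⇐ diisopropyl squarate + PhLi; ketene acetal ⇐ 4-ethynylanisole + methyl diazo(4-methoxyphenyl)acetate. Ring order: four-membered ring bought, six-membered ring in step 6, lactone in step 7.

Key step: step 6

Remark: the target has no stereocentre and no stereogenic double bond, so its constitution defines it completely. Stereogenic elements in intermediates (α-carbon of the esters, carbinol carbon, allene axis) form without control and are all erased.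

Step 1
Reactants: 1 3,4-diisopropoxycyclobut-3-ene-1,2-dione (diisopropyl squarate); 2 phenyllithium
Product: 4 3-isopropoxy-4-phenylcyclobut-3-ene-1,2-dione, via carbinol adduct 3 (not isolated)
Conditions: PhLi, THF, −78 °C; then conc. HCl, CH2Cl2, rt
Reagents that add atoms: none
Why: 1,2-addition of the aryllithium to one squarate carbonyl, then acid-mediated loss of isopropanol from the vinylogous hemiketal (the standard squarate-to-semisquarate sequence), should give the 3-alkoxy-4-arylcyclobutenedione.

Step 2
Reactants: 5 methyl 2-(4-methoxyphenyl)acetate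
Product: 6 methyl 2-diazo-2-(4-methoxyphenyl)acetate
Conditions: 4-acetamidobenzenesulfonyl azide, DBU, MeCN, 0 °C → rt
Reagents that add atoms: 4-acetamidobenzenesulfonyl azide, CC(=O)Nc1ccc(cc1)S(=O)(=O)N=[N+]=[N-]
Why: Regitz diazo transfer to the activated benzylic α-carbon of an arylacetate is routine and should give the donor/acceptor diazo ester.

Step 3
Reactants: 6 methyl 2-diazo-2-(4-methoxyphenyl)acetate; 7 1-ethynyl-4-methoxybenzene
Product: 8 methyl 2,4-bis(4-methoxyphenyl)but-3-ynoate (racemic)
Conditions: CuI (10 mol %), MeCN, rt, slow addition of 6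
Reagents that add atoms: none
Why: Copper-catalysed carbene/alkyne cross-coupling (copper acetylide, migratory insertion of the copper carbene, protonation) should give the 3-alkynoate; a prototropic shift to the allenoate would be harmless because both isomers give the same enolate in step 4.

Step 4
Reactants: 8 methyl 2,4-bis(4-methoxyphenyl)but-3-ynoate
Product: 10 tert-butyl{[1-methoxy-2,4-bis(4-methoxyphenyl)but-1-en-3-yn-1-yl]oxy}dimethylsilane, via lithium enolate 9 (not isolated)
Conditions: LDA, THF, −78 °C; TBSCl, DMPU, −78 °C → rt; pentane, filtration, used crude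
Reagents that add atoms: tert-butyldimethylsilyl chloride, CC(C)(C)[Si](C)(C)Cl
Why: Deprotonation of the doubly activated α-C–H and O-silylation of the ester enolate in the presence of DMPU (silyl ketene acetal formation) should give the conjugated enyne ketene acetal, whose double-bond geometry is irrelevant.

Step 5
Reactants: 10 tert-butyl{[1-methoxy-2,4-bis(4-methoxyphenyl)but-1-en-3-yn-1-yl]oxy}dimethylsilane; 4 3-isopropoxy-4-phenylcyclobut-3-ene-1,2-dione
Product: 11 methyl 4-(1-hydroxy-2-isopropoxy-4-oxo-3-phenylcyclobut-2-en-1-yl)-2,4-bis(4-methoxyphenyl)buta-2,3-dienoate (mixture of racemic diastereomers)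
Conditions: TiCl4 (1.1 equiv), CH2Cl2, −78 °C; then H2O/pH 7 buffer, cold work-up, kept cold
Reagents that add atoms: none
Why: In this alkynylogous Mukaiyama aldol addition the γ-carbon (alkyne terminus) of 10, whose α-carbon is fully substituted, should attack the ketone carbonyl next to C–OiPr of the titanium-activated dione (the other carbonyl is a deactivated vinylogous ester) and give the tetrasubstituted allene; the carbinol centre and allene axis form without control and are destroyed in steps 6 and 7.

Step 6
Reactants: 11 methyl 4-(1-hydroxy-2-isopropoxy-4-oxo-3-phenylcyclobut-2-en-1-yl)-2,4-bis(4-methoxyphenyl)buta-2,3-dienoate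
Product: 14 methyl 2-[4-isopropoxy-2-(4-methoxyphenyl)-3,6-dioxo-5-phenylcyclohexa-1,4-dien-1-yl]-2-(4-methoxyphenyl)acetate (racemic), via allenyl vinylketene 12 (not isolated), via o-quinone methide 13 (not isolated)
Conditions: PhMe (degassed, 0.02 M), 100 °C
Reagents that add atoms: none
Why: Heating should trigger conrotatory 4π electrocyclic opening of the C5–C7a bond of the cyclobutenone with the hydroxyl rotating outward (torquoselectivity of donor substituents), which places the allenyl group cis to the new ketene in 12. The ketene carbon C7a should then bond to the central allene carbon C3a in a 6π electrocyclization (the ring C3a–C4–C5–C6–C7–C7a closes in the disrotatory electrocyclic mode), giving o-quinone methide 13 in which the second allene π-bond has become the exocyclic C3=C3a bond. A 1,5-hydrogen shift from the C5 hydroxyl to C3 (dienol-to-ketone tautomerisation) should relieve the strain of the tetrasubstituted exocyclic alkene and deliver the fully substituted p-quinone 14. The closest known reaction type is the thermal ring expansion of 4-allenyl-4-hydroxycyclobutenones to o-quinone methides and of 4-alkenyl analogues to hydroquinones (Moore-type ring expansion). The only new stereocentre (C3) forms as a racemate and is removed in step 7. The step needs regiocontrol over six different ring substituents, and the connectivity of 11 secures it, because every substituent is already bonded to the atom that becomes its ring carbon and only one six-membered closure is possible.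

Step 7
Reactants: 14 methyl 2-[4-isopropoxy-2-(4-methoxyphenyl)-3,6-dioxo-5-phenylcyclohexa-1,4-dien-1-yl]-2-(4-methoxyphenyl)acetate
Product: 16 peniophorin (5-hydroxy-3,4-bis(4-hydroxyphenyl)-7-phenyl-1-benzofuran-2,6-dione), via deprotected hydroxyquinone ester 15 (not isolated)
Conditions: BBr3 (excess), CH2Cl2, −78 °C → rt; then H2O/2 M HCl, AcOH, 50 °C
Reagents that add atoms: none
Why: Boron tribromide should cleave the two aryl methyl ethers and the vinylogous isopropyl ester (Lewis acid ether cleavage), after which hydroxyquinone 15 should tautomerise to the C7a-enol/C3=C3a quinone methide and close the five-membered enol lactone (5-exo-trig acyl substitution) with loss of methanol, the conjugated lactone being the thermodynamic sink.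

**Compound list**
1 | 3,4-diisopropoxycyclobut-3-ene-1,2-dione | CC(C)OC1=C(OC(C)C)C(=O)C1=O | starting material
2 | phenyllithium | [Li]c1ccccc1 | starting material
3 | 4-hydroxy-2,3-diisopropoxy-4-phenylcyclobut-2-en-1-one | CC(C)OC1=C(OC(C)C)C(O)(c2ccccc2)C1=O | intermediate
4 | 3-isopropoxy-4-phenylcyclobut-3-ene-1,2-dione | CC(C)OC1=C(c2ccccc2)C(=O)C1=O | intermediate
5 | methyl 2-(4-methoxyphenyl)acetate | COC(=O)Cc1ccc(OC)cc1 | starting material
6 | methyl 2-diazo-2-(4-methoxyphenyl)acetate | COC(=O)C(=[N+]=[N-])c1ccc(OC)cc1 | intermediate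
7 | 1-ethynyl-4-methoxybenzene | C#Cc1ccc(OC)cc1 | starting material
8 | methyl 2,4-bis(4-methoxyphenyl)but-3-ynoate | COC(=O)C(C#Cc1ccc(OC)cc1)c1ccc(OC)cc1 | intermediate
9 | lithium 1-methoxy-2,4-bis(4-methoxyphenyl)but-1-en-3-yn-1-olate | [Li+].COC([O-])=C(C#Cc1ccc(OC)cc1)c1ccc(OC)cc1 | intermediate
10 | tert-butyl{[1-methoxy-2,4-bis(4-methoxyphenyl)but-1-en-3-yn-1-yl]oxy}dimethylsilane | COC(O[Si](C)(C)C(C)(C)C)=C(C#Cc1ccc(OC)cc1)c1ccc(OC)cc1 | intermediate
11 | methyl 4-(1-hydroxy-2-isopropoxy-4-oxo-3-phenylcyclobut-2-en-1-yl)-2,4-bis(4-methoxyphenyl)buta-2,3-dienoate | COC(=O)C(c1ccc(OC)cc1)=C=C(c1ccc(OC)cc1)C1(O)C(OC(C)C)=C(c2ccccc2)C1=O | intermediate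
12 | methyl 5-hydroxy-6-isopropoxy-2,4-bis(4-methoxyphenyl)-8-oxo-7-phenylocta-2,3,5,7-tetraenoate | COC(=O)C(c1ccc(OC)cc1)=C=C(c1ccc(OC)cc1)C(O)=C(OC(C)C)C(c1ccccc1)=C=O | intermediate
13 | methyl 2-[3-hydroxy-4-isopropoxy-2-(4-methoxyphenyl)-6-oxo-5-phenylcyclohexa-2,4-dien-1-ylidene]-2-(4-methoxyphenyl)acetate | COC(=O)C(c1ccc(OC)cc1)=C1C(=O)C(c2ccccc2)=C(OC(C)C)C(O)=C1c1ccc(OC)cc1 | intermediate
14 | methyl 2-[4-isopropoxy-2-(4-methoxyphenyl)-3,6-dioxo-5-phenylcyclohexa-1,4-dien-1-yl]-2-(4-methoxyphenyl)acetate | COC(=O)C(c1ccc(OC)cc1)C1=C(c2ccc(OC)cc2)C(=O)C(OC(C)C)=C(c2ccccc2)C1=O | intermediate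
15 | methyl 2-[4-hydroxy-2-(4-hydroxyphenyl)-3,6-dioxo-5-phenylcyclohexa-1,4-dien-1-yl]-2-(4-hydroxyphenyl)acetate | COC(=O)C(c1ccc(O)cc1)C1=C(c2ccc(O)cc2)C(=O)C(O)=C(c2ccccc2)C1=O | intermediate
16 | peniophorin, 5-hydroxy-3,4-bis(4-hydroxyphenyl)-7-phenyl-1-benzofuran-2,6-dione | O=C1OC2=C(c3ccccc3)C(=O)C(O)=C(c3ccc(O)cc3)C2=C1c1ccc(O)cc1 | target

**Step count**
Total steps: 7. Longest linear sequence: 6 (steps 2–7); step 1 is a one-step branch that joins in step 5.

**Steps most likely to fail**

Step 5. The addition may lose site selectivity in three ways: bond formation through the α-carbon of the ketene acetal, attack at the vinylogous-ester carbonyl or at the isopropoxy-bearing ring carbon (addition–elimination), and Lewis-acid ionisation of the tertiary carbinol once formed. The fallback sets out from 4, uses alkyne 8 and returns at 14, and replaces carbonyl addition by a metal-mediated alkyne insertion. Oxidative insertion of chlorotris(triphenylphosphine)cobalt(I) into the acyl–acyl bond of 4 should give the maleoylcobalt complex chloro(2-isopropoxy-3-phenylmaleoyl)bis(triphenylphosphine)cobalt F1. Treatment of F1 with 8 and AgBF4 in MeCN should build quinone 14 by alkyne insertion and reductive elimination. The isomer from the opposite alkyne orientation would have to be separated.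

Step 6. The ring-opened ketene may be diverted before the 6π closure (capture by the hydroxyl after inward rotation, intermolecular trapping or oligomerisation), or the 1,5-hydrogen shift may be slow and leave a reactive quinone methide that oligomerises. The fallback sets out from 4 and returns at 14, and uses the ordinary alkenyl version of the ring expansion, with the arylacetate unit added afterwards.
- 1-(4-Methoxyphenyl)vinyllithium F2 (from commercial 1-(1-bromovinyl)-4-methoxybenzene and t-BuLi, THF, −78 °C) should add to 4 to give 4-hydroxy-3-isopropoxy-4-[1-(4-methoxyphenyl)ethenyl]-2-phenylcyclobut-2-en-1-one F3.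
- Thermolysis in toluene should give 3-isopropoxy-5-(4-methoxyphenyl)-2-phenylbenzene-1,4-diol F4, and Ag2O should oxidise it to 3-isopropoxy-5-(4-methoxyphenyl)-2-phenylcyclohexa-2,5-diene-1,4-dione F5, which has one free ring position (C3a).
- Mukaiyama–Michael addition of tert-butyl{[1-methoxy-2-(4-methoxyphenyl)ethenyl]oxy}dimethylsilane F6 (from 5, LDA, TBSCl) to that position (TiCl4, CH2Cl2, −78 °C) should give methyl 2-[2,5-dihydroxy-4-isopropoxy-6-(4-methoxyphenyl)-3-phenylphenyl]-2-(4-methoxyphenyl)acetate F7.
- Ag2O oxidation of F7 should return to 14.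

Step 7. Ether cleavage on the electrophilic quinone may be incomplete or accompanied by bromide addition, and the deprotected quinone may fail to tautomerise and lactonise cleanly. The fallback sets out from 14 and returns at 16, and moves the deprotection to the aromatic oxidation level with an oxidative dearomatisation at the end.
- Reduction of 14 with Na2S2O4 should give the hydroquinone ester F7 described above, and acid (TsOH, PhMe, 80 °C) should lactonise it to 5-hydroxy-6-isopropoxy-3,4-bis(4-methoxyphenyl)-7-phenyl-1-benzofuran-2(3H)-one F8.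
- BBr3 should convert F8 into 5,6-dihydroxy-3,4-bis(4-hydroxyphenyl)-7-phenyl-1-benzofuran-2(3H)-one F9.
- Oxidation of the catechol F9 with air or Ag2O to the o-quinone, followed by tautomerisation, should give 16.

**Further compounds**
F1 | step 5 | chloro(2-isopropoxy-3-phenylmaleoyl)bis(triphenylphosphine)cobalt | CC(C)OC1=C(c2ccccc2)C(=O)[Co-2](Cl)([P+](c2ccccc2)(c2ccccc2)c2ccccc2)([P+](c2ccccc2)(c2ccccc2)c2ccccc2)C1=O
F2 | step 6 | 1-(4-methoxyphenyl)vinyllithium | [Li]C(=C)c1ccc(OC)cc1
F3 | step 6 | 4-hydroxy-3-isopropoxy-4-[1-(4-methoxyphenyl)ethenyl]-2-phenylcyclobut-2-en-1-one | C=C(c1ccc(OC)cc1)C1(O)C(OC(C)C)=C(c2ccccc2)C1=O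
F4 | step 6 | 3-isopropoxy-5-(4-methoxyphenyl)-2-phenylbenzene-1,4-diol | CC(C)Oc1c(O)c(-c2ccc(OC)cc2)cc(O)c1-c1ccccc1
F5 | step 6 | 3-isopropoxy-5-(4-methoxyphenyl)-2-phenylcyclohexa-2,5-diene-1,4-dione | CC(C)OC1=C(c2ccccc2)C(=O)C=C(c2ccc(OC)cc2)C1=O
F6 | step 6 | tert-butyl{[1-methoxy-2-(4-methoxyphenyl)ethenyl]oxy}dimethylsilane | COC(O[Si](C)(C)C(C)(C)C)=Cc1ccc(OC)cc1
F7 | step 6 | methyl 2-[2,5-dihydroxy-4-isopropoxy-6-(4-methoxyphenyl)-3-phenylphenyl]-2-(4-methoxyphenyl)acetate | COC(=O)C(c1ccc(OC)cc1)c1c(O)c(-c2ccccc2)c(OC(C)C)c(O)c1-c1ccc(OC)cc1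
F8 | step 7 | 5-hydroxy-6-isopropoxy-3,4-bis(4-methoxyphenyl)-7-phenyl-1-benzofuran-2(3H)-one | O=C1Oc2c(-c3ccccc3)c(OC(C)C)c(O)c(-c3ccc(OC)cc3)c2C1c1ccc(OC)cc1
F9 | step 7 | 5,6-dihydroxy-3,4-bis(4-hydroxyphenyl)-7-phenyl-1-benzofuran-2(3H)-one | O=C1Oc2c(-c3ccccc3)c(O)c(O)c(-c3ccc(O)cc3)c2C1c1ccc(O)cc1
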